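**Strategy.** Both perhydrobenzoxepine halves are cut from one intermediate, whose cyclohexane is built by a (3+3) annulation. A 4-alkylthiolan-3-one and ethyl 3-methyl-2-oxobut-3-enoate are joined by Michael addition at the sulfur-flanked CH2 and bridging aldol closure at the branched α′-carbon. This forms, in one operation, the CH2–CH2 bond and the bond between the methyl-bearing quaternary carbon and the tertiary carbinol carbon of ring C (the hydroxylated cyclohexane), exploiting the 1,3-relation of its carbinol and ring-fusion ether carbons (an aldol pattern). The sulfur bridge, excised later with Raney Ni, becomes the angular methyl and forces the quaternary centre. Dehydration and deconjugation convert the same product into ring B (the methylenecyclohexane).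

Key step: step 5

Ring labels: A = acetoxy-oxepane, B = methylenecyclohexane, C = hydroxylated cyclohexane, D = oxepanone.

Remark: the absolute sense of induction of the cinchona amine in step 5 is assumed from the usual enamine shielding model; the quinidine-derived pseudoenantiomer would give the mirror-image series.

**Route**

Step 1
Reactants: 1 methyl 4-oxotetrahydrothiophene-3-carboxylate; 2 5-bromo-2-methylpent-2-ene
Product: 3 methyl 3-(4-methylpent-3-en-1-yl)-4-oxotetrahydrothiophene-3-carboxylate (racemic)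
Conditions: K2CO3, NaI (cat.), acetone, reflux
Reagents that add atoms: none
Why: C-alkylation (SN2) of the cyclic β-keto ester enolate by the primary bromide should place the future ring D side chain on the carbon that later becomes the quaternary centre, with no stereochemistry at stake.

Step 2
Reactants: 3 methyl 3-(4-methylpent-3-en-1-yl)-4-oxotetrahydrothiophene-3-carboxylate
Product: 4 4-(4-methylpent-3-en-1-yl)thiolan-3-one (racemic and epimerisable)
Conditions: LiCl, H2O, DMSO, 140 °C
Reagents that add atoms: none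
Why: Krapcho dealkoxycarbonylation should remove the activating ester and leave a ketone flanked by S–CH2 on one side and the side-chain CH on the other.

Step 3
Reactants: 5 ethyl 3-methyl-2-oxobutanoate
Product: 6 ethyl 3-bromo-3-methyl-2-oxobutanoate
Conditions: Br2, CH2Cl2, 0 °C to rt
Reagents that add atoms: bromine BrBr
Why: acid-catalysed α-bromination through the only available enol should give the tertiary α-bromo keto ester.

Step 4
Reactants: 6 ethyl 3-bromo-3-methyl-2-oxobutanoate
Product: 7 ethyl 3-methyl-2-oxobut-3-enoate (used at once as a solution)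
Conditions: Et3N, Et2O, 0 °C
Reagents that add atoms: none
Why: E2 dehydrobromination should give the α-methyl vinyl keto ester, an acceptor whose keto group has no α′-hydrogen.

Step 5
Reactants: 4 4-(4-methylpent-3-en-1-yl)thiolan-3-one; 7 ethyl 3-methyl-2-oxobut-3-enoate
Product: 9 ethyl (1R,2S,3S,5S)-2-hydroxy-3-methyl-1-(4-methylpent-3-en-1-yl)-8-oxo-6-thiabicyclo[3.2.1]octane-2-carboxylate, via Michael adduct 8 (not isolated)
Conditions: 9-amino-9-deoxy-epi-quinine (20 mol %), salicylic acid (40 mol %), toluene, 0 °C to rt, slow addition of 7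
Reagents that add atoms: none
Why: Proposed new method: the primary-amine catalyst should condense with 4 to the less substituted enamine at the sulfur-flanked CH2, which adds 1,4 to the methylene of 7 (Michael step, setting the sulfur-bearing bridgehead under catalyst control), after which the imine tautomerises to the enamine at the side-chain carbon and this attacks the activated keto-ester carbonyl. The closest known reactions are the amine-catalysed formal (3+3) α,α′-annulation of cyclic ketones with β,γ-unsaturated α-keto esters and the Stork enamine α,α′-annulation, and what is new is the α′-branched ketone (quaternary bridgehead) together with the α-methyl, β-unsubstituted acceptor. The cyclohexanone ring closes by a 6-(enolendo)-exo-trig aldol that bridges the thiolanone, so the quaternary carbon can only form with its CH2S bond axial and the side chain equatorial. The hydroxyl should end axial and anti to the thia bridge (ester equatorial, hydrogen-bonded transition state) and the C3 methyl equatorial, because the stereocentre next to the keto ester equilibrates by enolisation before ring closure (Curtin–Hammett). The step needs enamine formation at C2 before C4 of the thiolanone, conjugate instead of carbonyl addition and no Robinson-type closure, which are secured by the strain of the tetrasubstituted alternative enamine, the soft enamine nucleophile and the absence of α′-hydrogens in 7.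

Step 6
Reactants: 9 ethyl (1R,2S,3S,5S)-2-hydroxy-3-methyl-1-(4-methylpent-3-en-1-yl)-8-oxo-6-thiabicyclo[3.2.1]octane-2-carboxylate
Product: 10 ethyl (1S,2S,3S,5S,8R)-2,8-dihydroxy-3-methyl-1-(4-methylpent-3-en-1-yl)-6-thiabicyclo[3.2.1]octane-2-carboxylate
Conditions: Me4NBH(OAc)3, MeCN–AcOH (1:1), −30 to 0 °C
Reagents that add atoms: none
Why: Evans–Saksena reduction should deliver hydride intramolecularly from the axial tertiary hydroxyl (1,3-diaxial to the bridging ketone), so the new hydroxyl falls on the thia-bridge side, anti to the tertiary one, which is the equatorial ring-fusion oxygen of the target.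

Step 7
Reactants: 10 ethyl (1S,2S,3S,5S,8R)-2,8-dihydroxy-3-methyl-1-(4-methylpent-3-en-1-yl)-6-thiabicyclo[3.2.1]octane-2-carboxylate
Product: 11 ethyl (1S,2R,3S,6S)-1,3-dihydroxy-2,6-dimethyl-2-(4-methylpent-3-en-1-yl)cyclohexane-1-carboxylate
Conditions: Raney Ni (W-2, deactivated in refluxing acetone), EtOH, rt
Reagents that add atoms: none
Why: Raney Ni desulfurisation (hydrogenolysis of both C–S bonds) should turn the bridging CH2S into the angular methyl and the sulfur-bearing bridgehead into the ring CH2 without touching a stereocentre, the deactivated catalyst sparing the trisubstituted alkene.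

Step 8
Reactants: 11 ethyl (1S,2R,3S,6S)-1,3-dihydroxy-2,6-dimethyl-2-(4-methylpent-3-en-1-yl)cyclohexane-1-carboxylate
Product: 12 ethyl (1S,2R,3S,6S)-2-{2-[(2R)-3,3-dimethyloxiran-2-yl]ethyl}-1,3-dihydroxy-2,6-dimethylcyclohexane-1-carboxylate
Conditions: D-fructose-derived Shi ketone (30 mol %), KHSO5, K2CO3, Bu4NHSO4, MeCN–CH2(OMe)2–aq. Na2B4O7 buffer, 0 °C
Reagents that add atoms: potassium peroxymonosulfate [K+].[O-]S(=O)(=O)OO
Why: Shi epoxidation of the 2-methylalk-2-ene terminus is reagent-controlled and should give the (R)-epoxide, which fixes the later C3 configuration of ring A.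

Step 9
Reactants: 12 ethyl (1S,2R,3S,6S)-2-{2-[(2R)-3,3-dimethyloxiran-2-yl]ethyl}-1,3-dihydroxy-2,6-dimethylcyclohexane-1-carboxylate
Product: 13 ethyl (3R,5aR,6S,7S,9aS)-3,6-dihydroxy-2,2,5a,7-tetramethyldecahydro-1-benzoxepine-6-carboxylate
Conditions: (1S)-10-camphorsulfonic acid (10 mol %), CH2Cl2, −20 °C
Reagents that add atoms: none
Why: acid-catalysed 7-endo epoxide opening by the equatorial secondary hydroxyl at the tertiary epoxide carbon (Markovnikov bias of the gem-dimethyl terminus) should close the trans-fused oxepane with the C3–O bond untouched, so (3R) is retained, while the tertiary α-hydroxy-ester hydroxyl is hindered and deactivated.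

Step 10
Reactants: 13 ethyl (3R,5aR,6S,7S,9aS)-3,6-dihydroxy-2,2,5a,7-tetramethyldecahydro-1-benzoxepine-6-carboxylate
Product: 14 ethyl (3R,5aR,6S,7S,9aS)-3-(tert-butyldimethylsilyloxy)-6-hydroxy-2,2,5a,7-tetramethyldecahydro-1-benzoxepine-6-carboxylate
Conditions: TBSCl, imidazole, DMAP (cat.), DMF, 40 °C
Reagents that add atoms: tert-butyldimethylsilyl chloride CC(C)(C)[Si](C)(C)Cl
Why: silylation should take the secondary hydroxyl only, since the tertiary α-hydroxy-ester hydroxyl is far more hindered.

Step 11
Reactants: 14 ethyl (3R,5aR,6S,7S,9aS)-3-(tert-butyldimethylsilyloxy)-6-hydroxy-2,2,5a,7-tetramethyldecahydro-1-benzoxepine-6-carboxylate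
Product: 15 ethyl (3R,5aS,9aS)-3-(tert-butyldimethylsilyloxy)-2,2,5a,7-tetramethyl-2,3,4,5,5a,8,9,9a-octahydro-1-benzoxepine-6-carboxylate
Conditions: SOCl2, pyridine, CH2Cl2, 0 °C
Reagents that add atoms: none
Why: anti-E2 dehydration through the chlorosulfite should use the only β-hydrogen, which is trans-diaxial to the axial hydroxyl, and give the tetrasubstituted conjugated ester.

Step 12
Reactants: 15 ethyl (3R,5aS,9aS)-3-(tert-butyldimethylsilyloxy)-2,2,5a,7-tetramethyl-2,3,4,5,5a,8,9,9a-octahydro-1-benzoxepine-6-carboxylate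
Product: 17 ethyl (3R,5aS,6R,9aS)-3-(tert-butyldimethylsilyloxy)-2,2,5a-trimethyl-7-methylidenedecahydro-1-benzoxepine-6-carboxylate, via lithium dienolate 16 (not isolated)
Conditions: LiN(i-Pr)2, THF–HMPA, −78 °C; then AcOH, −78 °C
Reagents that add atoms: none
Why: deconjugation by kinetic γ-deprotonation at the methyl cis to the ester and α-protonation of the dienolate from the face opposite the axial angular methyl should give the exocyclic methylene with the ester equatorial (6R), which is also the more stable epimer.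

Step 13
Reactants: 17 ethyl (3R,5aS,6R,9aS)-3-(tert-butyldimethylsilyloxy)-2,2,5a-trimethyl-7-methylidenedecahydro-1-benzoxepine-6-carboxylate
Product: 18 [(3R,5aS,6R,9aS)-3-(tert-butyldimethylsilyloxy)-2,2,5a-trimethyl-7-methylidenedecahydro-1-benzoxepin-6-yl]methanol
Conditions: LiAlH4, Et2O, 0 °C
Reagents that add atoms: none
Why: hydride reduction of the ester should be faster than any epimerisation or reconjugation of the β,γ-unsaturated ester.

Step 14
Reactants: 18 [(3R,5aS,6R,9aS)-3-(tert-butyldimethylsilyloxy)-2,2,5a-trimethyl-7-methylidenedecahydro-1-benzoxepin-6-yl]methanol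
Product: 19 tert-butyl{[(3R,5aS,6R,9aS)-6-(iodomethyl)-2,2,5a-trimethyl-7-methylidenedecahydro-1-benzoxepin-3-yl]oxy}dimethylsilane
Conditions: I2, PPh3, imidazole, CH2Cl2, 0 °C to rt
Reagents that add atoms: iodine II
Why: Appel-type (Garegg–Samuelsson) iodination of the primary alcohol proceeds at a non-stereogenic carbon and should give the AB-ring iodide.

Step 15
Reactants: 13 ethyl (3R,5aR,6S,7S,9aS)-3,6-dihydroxy-2,2,5a,7-tetramethyldecahydro-1-benzoxepine-6-carboxylate
Product: 20 (3R,5aR,6S,7S,9aS)-6-(hydroxymethyl)-2,2,5a,7-tetramethyldecahydro-1-benzoxepine-3,6-diol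
Conditions: LiAlH4, THF, 0 °C to rt
Reagents that add atoms: none
Why: LiAlH4 reduction of the hindered α-hydroxy ester should give the 1,2-diol needed for the spiro-epoxide.

Step 16
Reactants: 20 (3R,5aR,6S,7S,9aS)-6-(hydroxymethyl)-2,2,5a,7-tetramethyldecahydro-1-benzoxepine-3,6-diol
Product: 22 (3R,5aR,6S,7S,9aS)-2,2,5a,7-tetramethyloctahydro-2H-spiro[1-benzoxepine-6,2′-oxiran]-3-ol, via primary tosylate 21 (not isolated)
Conditions: TsCl (1.1 equiv), Et3N, DMAP (cat.), CH2Cl2, 0 °C; then K2CO3, MeOH, rt
Reagents that add atoms: none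
Why: selective sulfonylation of the primary hydroxyl followed by intramolecular Williamson closure by the tertiary alkoxide should give the spiro-epoxide with the C–O bond at the carbinol carbon retained.

Step 17
Reactants: 19 tert-butyl{[(3R,5aS,6R,9aS)-6-(iodomethyl)-2,2,5a-trimethyl-7-methylidenedecahydro-1-benzoxepin-3-yl]oxy}dimethylsilane; 22 (3R,5aR,6S,7S,9aS)-2,2,5a,7-tetramethyloctahydro-2H-spiro[1-benzoxepine-6,2′-oxiran]-3-ol
Product: 25 ring A tert-butyldimethylsilyl ether of the tetracycle bearing the (3′R)-hydroxyl in ring D, via organolithium 23 (not isolated), via lithium alkoxide 24 (not isolated)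
Conditions: 19, t-BuLi (2.1 equiv), Et2O–pentane, −78 °C; 22, n-BuLi (1.0 equiv), THF, −78 °C; combine, BF3·OEt2, −78 °C
Reagents that add atoms: none
Why: lithium–iodine exchange followed by BF3-assisted SN2 opening of the epoxide at its CH2 should join the halves through the two-carbon link and release the tertiary hydroxyl of ring C with its configuration unchanged.

Step 18
Reactants: 25 ring A tert-butyldimethylsilyl ether of the tetracycle bearing the (3′R)-hydroxyl in ring D
Product: 26 ring A tert-butyldimethylsilyl ether of the tetracycle bearing the ring D ketone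
Conditions: Dess–Martin periodinane, NaHCO3, CH2Cl2, rt
Reagents that add atoms: none
Why: Dess–Martin oxidation should convert the only secondary hydroxyl into the ring D ketone and leave the tertiary alcohol and the exocyclic alkene alone.

Step 19
Reactants: 26 ring A tert-butyldimethylsilyl ether of the tetracycle bearing the ring D ketone
Product: 27 free ring A alcohol corresponding to the target
Conditions: HF·pyridine, THF, 0 °C to rt
Reagents that add atoms: none
Why: fluoride-mediated desilylation under non-basic conditions should free the (3R)-hydroxyl of ring A.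

Step 20
Reactants: 27 free ring A alcohol corresponding to the target
Product: 28 target
Conditions: Ac2O, pyridine, DMAP (cat.), CH2Cl2, rt
Reagents that add atoms: acetic anhydride CC(=O)OC(C)=O
Why: DMAP-catalysed acetylation should take the secondary hydroxyl with retention, the hindered tertiary hydroxyl of ring C staying free.

**Compound list**

1 | methyl 4-oxotetrahydrothiophene-3-carboxylate | COC(=O)C1CSCC1=O | starting material
2 | 5-bromo-2-methylpent-2-ene | CC(C)=CCCBr | starting material
3 | methyl 3-(4-methylpent-3-en-1-yl)-4-oxotetrahydrothiophene-3-carboxylate (racemic) | COC(=O)C1(CCC=C(C)C)CSCC1=O | intermediate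
4 | 4-(4-methylpent-3-en-1-yl)thiolan-3-one (racemic) | CC(C)=CCCC1CSCC1=O | intermediate
5 | ethyl 3-methyl-2-oxobutanoate | CCOC(=O)C(=O)C(C)C | starting material
6 | ethyl 3-bromo-3-methyl-2-oxobutanoate | CCOC(=O)C(=O)C(C)(C)Br | intermediate
7 | ethyl 3-methyl-2-oxobut-3-enoate | CCOC(=O)C(=O)C(C)=C | intermediate
8 | Michael adduct, ethyl 3-methyl-4-[(2S)-4-(4-methylpent-3-en-1-yl)-3-oxothiolan-2-yl]-2-oxobutanoate (other centres epimerising) | CCOC(=O)C(=O)C(C)C[C@@H]1SCC(CCC=C(C)C)C1=O | intermediate
9 | ethyl (1R,2S,3S,5S)-2-hydroxy-3-methyl-1-(4-methylpent-3-en-1-yl)-8-oxo-6-thiabicyclo[3.2.1]octane-2-carboxylate | CCOC(=O)[C@]1(O)[C@@H](C)C[C@@H]2SC[C@@]1(CCC=C(C)C)C2=O | intermediate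
10 | ethyl (1S,2S,3S,5S,8R)-2,8-dihydroxy-3-methyl-1-(4-methylpent-3-en-1-yl)-6-thiabicyclo[3.2.1]octane-2-carboxylate | CCOC(=O)[C@]1(O)[C@@H](C)C[C@@H]2SC[C@@]1(CCC=C(C)C)[C@H]2O | intermediate
11 | ethyl (1S,2R,3S,6S)-1,3-dihydroxy-2,6-dimethyl-2-(4-methylpent-3-en-1-yl)cyclohexane-1-carboxylate | CCOC(=O)[C@]1(O)[C@@H](C)CC[C@H](O)[C@@]1(C)CCC=C(C)C | intermediate
12 | ethyl (1S,2R,3S,6S)-2-{2-[(2R)-3,3-dimethyloxiran-2-yl]ethyl}-1,3-dihydroxy-2,6-dimethylcyclohexane-1-carboxylate | CCOC(=O)[C@]1(O)[C@@H](C)CC[C@H](O)[C@@]1(C)CC[C@H]1OC1(C)C | intermediate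
13 | ethyl (3R,5aR,6S,7S,9aS)-3,6-dihydroxy-2,2,5a,7-tetramethyldecahydro-1-benzoxepine-6-carboxylate | CCOC(=O)[C@]1(O)[C@@H](C)CC[C@@H]2OC(C)(C)[C@H](O)CC[C@@]12C | intermediate
14 | ethyl (3R,5aR,6S,7S,9aS)-3-(tert-butyldimethylsilyloxy)-6-hydroxy-2,2,5a,7-tetramethyldecahydro-1-benzoxepine-6-carboxylate | CCOC(=O)[C@]1(O)[C@@H](C)CC[C@@H]2OC(C)(C)[C@H](O[Si](C)(C)C(C)(C)C)CC[C@@]12C | intermediate
15 | ethyl (3R,5aS,9aS)-3-(tert-butyldimethylsilyloxy)-2,2,5a,7-tetramethyl-2,3,4,5,5a,8,9,9a-octahydro-1-benzoxepine-6-carboxylate | CCOC(=O)C1=C(C)CC[C@@H]2OC(C)(C)[C@H](O[Si](C)(C)C(C)(C)C)CC[C@@]12C | intermediate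
16 | lithium dienolate of 15 (exocyclic methylene ketene acetal) | CCOC(O[Li])=C1C(=C)CC[C@@H]2OC(C)(C)[C@H](O[Si](C)(C)C(C)(C)C)CC[C@@]12C | intermediate
17 | ethyl (3R,5aS,6R,9aS)-3-(tert-butyldimethylsilyloxy)-2,2,5a-trimethyl-7-methylidenedecahydro-1-benzoxepine-6-carboxylate | CCOC(=O)[C@@H]1C(=C)CC[C@@H]2OC(C)(C)[C@H](O[Si](C)(C)C(C)(C)C)CC[C@@]12C | intermediate
18 | [(3R,5aS,6R,9aS)-3-(tert-butyldimethylsilyloxy)-2,2,5a-trimethyl-7-methylidenedecahydro-1-benzoxepin-6-yl]methanol | OC[C@@H]1C(=C)CC[C@@H]2OC(C)(C)[C@H](O[Si](C)(C)C(C)(C)C)CC[C@@]12C | intermediate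
19 | tert-butyl{[(3R,5aS,6R,9aS)-6-(iodomethyl)-2,2,5a-trimethyl-7-methylidenedecahydro-1-benzoxepin-3-yl]oxy}dimethylsilane | IC[C@@H]1C(=C)CC[C@@H]2OC(C)(C)[C@H](O[Si](C)(C)C(C)(C)C)CC[C@@]12C | intermediate
20 | (3R,5aR,6S,7S,9aS)-6-(hydroxymethyl)-2,2,5a,7-tetramethyldecahydro-1-benzoxepine-3,6-diol | OC[C@]1(O)[C@@H](C)CC[C@@H]2OC(C)(C)[C@H](O)CC[C@@]12C | intermediate
21 | primary 4-methylbenzenesulfonate of 20 | Cc1ccc(cc1)S(=O)(=O)OC[C@]1(O)[C@@H](C)CC[C@@H]2OC(C)(C)[C@H](O)CC[C@@]12C | intermediate
22 | (3R,5aR,6S,7S,9aS)-2,2,5a,7-tetramethyloctahydro-2H-spiro[1-benzoxepine-6,2′-oxiran]-3-ol (epoxide oxygen on the face of the former tertiary hydroxyl) | C[C@H]1CC[C@@H]2OC(C)(C)[C@H](O)CC[C@@]2(C)[C@]13CO3 | intermediate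
23 | organolithium from 19 | [Li]C[C@@H]1C(=C)CC[C@@H]2OC(C)(C)[C@H](O[Si](C)(C)C(C)(C)C)CC[C@@]12C | intermediate
24 | lithium alkoxide of 22 | C[C@H]1CC[C@@H]2OC(C)(C)[C@H](O[Li])CC[C@@]2(C)[C@]13CO3 | intermediate
25 | ring A tert-butyldimethylsilyl ether of the tetracycle with (3′R)-hydroxyl in ring D in place of the ketone | C=C1CC[C@@H]2OC(C)(C)[C@H](O[Si](C)(C)C(C)(C)C)CC[C@@]2(C)[C@@H]1CC[C@]1(O)[C@@H](C)CC[C@@H]2OC(C)(C)[C@H](O)CC[C@]21C | intermediate
26 | ring A tert-butyldimethylsilyl ether of the tetracycle bearing the ring D ketone | C=C1CC[C@@H]2OC(C)(C)[C@H](O[Si](C)(C)C(C)(C)C)CC[C@@]2(C)[C@@H]1CC[C@]1(O)[C@@H](C)CC[C@@H]2OC(C)(C)C(=O)CC[C@]21C | intermediate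
27 | free ring A alcohol corresponding to the target | C=C1CC[C@@H]2OC(C)(C)[C@H](O)CC[C@@]2(C)[C@@H]1CC[C@]1(O)[C@@H](C)CC[C@@H]2OC(C)(C)C(=O)CC[C@]21C | intermediate
28 | target | C=C1CC[C@@H]2OC(C)(C)[C@H](OC(C)=O)CC[C@@]2(C)[C@@H]1CC[C@]1(O)[C@@H](C)CC[C@@H]2OC(C)(C)C(=O)CC[C@]21C | target

**Count**

Total step count: 20. Longest linear sequence: 16 steps (1, 2, 5 to 14, 17 to 20).

**Steps most likely to fail**

Step 5 (Proposed new method). The enamine at the branched α′-carbon may form too slowly, so that the Michael adduct accumulates, or the catalyst may control the faces poorly. The fallback sets out from 4 and 7 and comes back at 9. The two would be combined with catalytic DBU in THF at 0 °C, a Stork-type α,α′-annulation under thermodynamic control. The sulfur-flanked α-carbon is the most acidic ketone position and adds to 7, and only the bridged aldol can follow because 7 has no α′-hydrogen. This gives racemic 9, that is 9 together with its enantiomer ent-9 F1, and preparative chromatography on a chiral stationary phase would deliver 9.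

Step 9. Opening at the secondary epoxide carbon (6-exo) may compete with the 7-endo mode, a loss of regioselectivity. The fallback sets out from 11 and comes back at 13. Markovnikov alkoxymercuration with Hg(OCOCF3)2 in MeCN at 0 °C lets the ring hydroxyl attack the tertiary alkene carbon and gives oxepanyl mercurial F2. Oxidative demercuration (NaBH4, O2, DMF) gives 13 mixed with its (3S)-epimer F3. Dess–Martin oxidation converges both on oxepanone F4, and reduction with (S)-2-methyl-CBS-oxazaborolidine and BH3·SMe2 should return the (3R)-alcohol 13.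

Step 17. The neopentyl-type epoxide opening may be outrun by BF3-induced rearrangement of the spiro-epoxide or by quenching of the organolithium. The fallback sets out from 19 (with 22) and comes back at 25. Iodide 19 is displaced with PhSO2Na in DMF at 60 °C to give sulfone F5. Its lithio derivative (n-BuLi, THF–HMPA, −78 °C) opens 22, used as its lithium alkoxide, at the methylene to give hydroxy sulfone F6. Reductive desulfonylation with Na(Hg) and Na2HPO4 in MeOH gives 25.

**Further compounds**

F1 | step 5 | ent-9, ethyl (1S,2R,3R,5R)-2-hydroxy-3-methyl-1-(4-methylpent-3-en-1-yl)-8-oxo-6-thiabicyclo[3.2.1]octane-2-carboxylate | CCOC(=O)[C@@]1(O)[C@H](C)C[C@H]2SC[C@]1(CCC=C(C)C)C2=O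
F2 | step 9 | oxepan-3-yl mercury trifluoroacetate corresponding to 13 (C3 epimers) | CCOC(=O)[C@]1(O)[C@@H](C)CC[C@@H]2OC(C)(C)C([Hg]OC(=O)C(F)(F)F)CC[C@@]12C
F3 | step 9 | (3S)-epimer of 13 | CCOC(=O)[C@]1(O)[C@@H](C)CC[C@@H]2OC(C)(C)[C@@H](O)CC[C@@]12C
F4 | step 9 | ethyl (5aR,6S,7S,9aS)-6-hydroxy-2,2,5a,7-tetramethyl-3-oxodecahydro-1-benzoxepine-6-carboxylate | CCOC(=O)[C@]1(O)[C@@H](C)CC[C@@H]2OC(C)(C)C(=O)CC[C@@]12C
F5 | step 17 | phenyl sulfone from 19 | O=S(=O)(C[C@@H]1C(=C)CC[C@@H]2OC(C)(C)[C@H](O[Si](C)(C)C(C)(C)C)CC[C@@]12C)c1ccccc1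
F6 | step 17 | 25 bearing a phenylsulfonyl group on the linker carbon next to ring B (epimers) | C=C1CC[C@@H]2OC(C)(C)[C@H](O[Si](C)(C)C(C)(C)C)CC[C@@]2(C)[C@@H]1C(C[C@]1(O)[C@@H](C)CC[C@@H]2OC(C)(C)[C@H](O)CC[C@]21C)S(=O)(=O)c1ccccc1
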